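Amounts first: the green and blue flasks hold the same starting material and initiator and differ in the amount of coupling partner.

the same everywhere: starting material 0.20 M; initiator 1 mol%

| charge | coupling partner | remark | time |
|---|---|---|---|
| green | 0.80 equiv | the very flask that is asked about, followed so far |  |
| blue | 0.54 equiv | run made earlier |  |
| flask | 0.800 equiv |  | 2.5 h |

| run | time / min | product / % | starting material / % |
|---|---|---|---|
| green | 8.00 | 21 | 75 |
| green | 25.0 | 56 | 43 |
| green | 40.0 | 70 | 30 |
| green | 60.0 | 81 | 22 |
| green | 90.0 | 79 | 19 |
| green | 120 | 81 | 23 |
| green | 150 | 80 | 19 |
| blue | 6.00 | 21 | 83 |
| blue | 10.0 | 29 | 72 |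
| blue | 15.0 | 37 | 62 |
| blue | 25.0 | 51 | 52 |
| blue | 30.0 | 54 | 45 |
| blue | 50.0 | 51 | 45 |
| blue | 80.0 | 54 | 44 |

(standard deviation of a reading: 1.5 percentage points)

- oak: at 2.5 h take out 90% of the by-product then present, then wait 50 min
- elm: change nothing and wait 50 min more
- ash: at 2.5 h add starting material, 50.0% of the amount charged, then wait 50 min
- birch: at 2.5 h add coupling partner, 100% of the amount charged, then wait 50 min

- the volume of additions can be left aside
- the numbers in the tables scatter with a standard deviation of 1.5 percentage points

- product, in percent of the starting material first charged, at 2.5 h
- the option that brings most further product ("none" if no option brings more than 2 percentage points) (oak / elm / ash / birch / none)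
- product present, in percent of the starting material first charged, after elm
- product present, in percent of the starting material first charged, after birch

The green flask looks contradictory. At 150 min it still reads 19% starting material, yet product reads 80%, much as at 60.0 min with 81%, although the first 8.00 min gave 21%. The blue flask also goes flat, but with 44% starting material still present, so no single amount of starting material marks the stop.

I divide each plateau by the partner charged. Blue averages 53.0% from 30.0 min on, which gives 0.981. Green averages 80.2% from 60.0 min on, which gives 1.00. Their mean 0.992 is the partner yield, the product made per equivalent of coupling partner charged. A value this close to one marks coupling partner as the limiting reagent.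

So I reckon the green flask at 79.4% at 2.5 h. Elm, oak and ash add no partner, so I expect this ceiling to stay. Birch gives twice the partner and a ceiling of 159%, so there the green flask's limit becomes its product plus starting material, 99.0%. The ceiling does not say how far 50 min gets.

The forecast gives 80.3% now, 80.3% after elm, birch as best, and 91% after birch, a figure it lowers for “some initiator decay”. Its first figure stands 0.90 points above mine, less than the scatter.

The flask gives 80.0% at 2.5 h, 80.0% after elm, and 91.8% after birch, a gain of 12 points.

2 second chain carrier → ended chains (k = 5.70 × 10⁶ M⁻¹ s⁻¹); coupling partner + first chain carrier → product + second chain carrier (k = 4.37 × 10⁵ M⁻¹ min⁻¹); initiator → 2 initiating radical (k = 0.00831 min⁻¹); starting material + second chain carrier → by-product + first chain carrier (k = 1.82 × 10⁵ M⁻¹ min⁻¹); starting material + initiating radical → capped initiator + first chain carrier (k = 3.50 × 10⁵ M⁻¹ s⁻¹); first chain carrier → ended carrier (k = 57.0 min⁻¹) At 150 min its free coupling partner stands at 0%, with 19.0% of the starting material free. With initiator lowered to 0.24 mol%, the flask's product at 2.5 h has moved by 5 points, and a run showing that move would go against the forecast's first figure. In the neighbour with 0.320 equiv of coupling partner, the partner yield gives 31.8% product, and that flask reaches 32.0% product at 2.5 h.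

The data come from a simulation on assumed constants.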